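**Retrosynthetic overview**
- The tetronic acid ring is attached last: its C5=CH bond comes from aldol condensation and dehydration of the (S)-α-methyl aldehyde 22 with C5-lithiated methyl 3-methyltetronate, followed by O-demethylation.
- The strategy rests on furan B, the 2,4-disubstituted furan: C2 carries the furan-3-ylmethyl group, C4 carries the chain, and C3 and C5 carry only hydrogen. C5 can therefore enter as a mixed-acetal carbon and the C3–C4 bond can be made by ring-closing metathesis, after which loss of methanol aromatises the ring.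
- The metathesis substrate is the mixed methyl acetal 18, made from the 2-methylidene aldehyde dimethyl acetal 13 and the racemic vinyl carbinol 17 (three steps from furan-3-carbaldehyde).
- The chain comes from a B-alkyl Suzuki coupling of the (S)-pentenyl silyl ether 5 (from the (R)-hydroxy ester 1, which supplies the only stereocentre) with the (E)-vinyl iodide 8 (from hex-5-yn-1-ol by carboalumination, which sets the trisubstituted alkene).
- Ring order: furan A is bought, furan B is built in step 14, and the tetronate ring is bought and joined in steps 18–20.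

Key step: step 14

**Remarks on the chemistry**
- The primary alcohol is carried as a tert-butyldiphenylsilyl ether, because the acetalisation, the acetal exchange and the aromatisation all run under acid.
- Carbinol 17 is used as the racemate, and 18, 19, 26 and 27 are diastereomer mixtures at centres that later become sp2.
- 3-Methyltetronic acid 23 is assumed to be commercially available.

**Route**

Step 1
Reactants: 1 methyl (R)-3-hydroxy-2-methylpropanoate
Product: 2 methyl (R)-3-((tert-butyldiphenylsilyl)oxy)-2-methylpropanoate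
Conditions: t-BuPh2SiCl, imidazole, CH2Cl2, 0 °C to rt
Reagents that add atoms: tert-butyl(chloro)diphenylsilane, CC(C)(C)[Si](Cl)(c1ccccc1)c1ccccc1
Why: Imidazole-mediated silylation of a primary alcohol should proceed without touching the α-stereocentre, since no strong base is present.

Step 2
Reactants: 2 methyl (R)-3-((tert-butyldiphenylsilyl)oxy)-2-methylpropanoate
Product: 3 (S)-3-((tert-butyldiphenylsilyl)oxy)-2-methylpropan-1-ol
Conditions: i-Bu2AlH (2.3 equiv), CH2Cl2, −78 to 0 °C; aqueous potassium sodium tartrate
Reagents that add atoms: none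
Why: Hydride reduction of the ester with excess i-Bu2AlH should give the primary alcohol and leave the silyl ether intact; the descriptor changes to S only through the priority switch.

Step 3
Reactants: 3 (S)-3-((tert-butyldiphenylsilyl)oxy)-2-methylpropan-1-ol
Product: 4 (R)-tert-butyl(3-iodo-2-methylpropoxy)diphenylsilane
Conditions: I2, PPh3, imidazole, CH2Cl2, 0 °C to rt
Reagents that add atoms: iodine, II
Why: Appel-type iodination (Garegg–Samuelsson conditions) is an SN2 displacement at the primary carbon, so the neighbouring stereocentre should be unaffected.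

Step 4
Reactants: 4 (R)-tert-butyl(3-iodo-2-methylpropoxy)diphenylsilane
Product: 5 (S)-tert-butyl((2-methylpent-4-en-1-yl)oxy)diphenylsilane
Conditions: CH2=CHMgBr (3 equiv), CuI (20 mol%), THF–DMPU, −30 to 0 °C
Reagents that add atoms: vinylmagnesium bromide, C=C[Mg]Br
Why: Copper-catalysed cross-coupling of a primary alkyl iodide with a vinyl Grignard reagent (Kochi-type) should replace iodide by vinyl at the CH2 carbon, leaving the stereocentre one carbon away unchanged.

Step 5
Reactants: 6 hex-5-yn-1-ol
Product: 8 (E)-6-iodo-5-methylhex-5-en-1-ol, via alkenylalane 7 (not isolated)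
Conditions: Me3Al (3 equiv), Cp2ZrCl2 (0.25 equiv), CH2Cl2, 0 °C to rt; then I2, THF, −30 to 0 °C
Reagents that add atoms: trimethylaluminium, C[Al](C)C; iodine, II
Why: Negishi zirconium-catalysed carboalumination adds methyl and aluminium syn across the terminal alkyne with methyl on the internal carbon, and iodinolysis with retention should give the E vinyl iodide.

Step 6
Reactants: 5 (S)-tert-butyl((2-methylpent-4-en-1-yl)oxy)diphenylsilane; 8 (E)-6-iodo-5-methylhex-5-en-1-ol
Product: 10 (S,E)-11-((tert-butyldiphenylsilyl)oxy)-5,10-dimethylundec-5-en-1-ol, via alkylborane 9 (not isolated)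
Conditions: 5, 9-BBN, THF, rt; then 8, Pd(dppf)Cl2 (5 mol%), AsPh3, Cs2CO3, DMF/H2O, rt
Reagents that add atoms: none
Why: In this Suzuki–Miyaura B-alkyl coupling, 9-BBN adds anti-Markovnikov to the terminal alkene and the palladium-catalysed coupling with the vinyl iodide should retain the E geometry and tolerate the free hydroxyl.

Step 7
Reactants: 10 (S,E)-11-((tert-butyldiphenylsilyl)oxy)-5,10-dimethylundec-5-en-1-ol
Product: 11 (S,E)-11-((tert-butyldiphenylsilyl)oxy)-5,10-dimethylundec-5-enal
Conditions: TEMPO (10 mol%), PhI(OAc)2, CH2Cl2, rt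
Reagents that add atoms: none
Why: Oxoammonium-mediated oxidation (TEMPO with PhI(OAc)2) should take the primary alcohol to the aldehyde and stop there, leaving the trisubstituted alkene and the silyl ether alone.

Step 8
Reactants: 11 (S,E)-11-((tert-butyldiphenylsilyl)oxy)-5,10-dimethylundec-5-enal
Product: 12 (S,E)-11-((tert-butyldiphenylsilyl)oxy)-5,10-dimethyl-2-methylideneundec-5-enal
Conditions: 37% aq. CH2O, pyrrolidine (10 mol%), propionic acid (10 mol%), i-PrOH, 45 °C
Reagents that add atoms: formaldehyde, C=O
Why: Organocatalytic α-methylenation (Mannich condensation of the enamine with formaldehyde, then amine elimination) should install the 1,1-disubstituted alkene on the only enolisable position.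

Step 9
Reactants: 12 (S,E)-11-((tert-butyldiphenylsilyl)oxy)-5,10-dimethyl-2-methylideneundec-5-enal
Product: 13 tert-butyl{[(2S,6E)-11,11-dimethoxy-2,7-dimethyl-10-methylideneundec-6-en-1-yl]oxy}diphenylsilane
Conditions: HC(OMe)3 (3 equiv), MeOH, pyridinium p-toluenesulfonate (5 mol%), rt
Reagents that add atoms: trimethyl orthoformate, COC(OC)OC; methanol, CO
Why: Acid-catalysed acetalisation with the orthoformate as water scavenger should give the dimethyl acetal, and the weak acid keeps conjugate addition of methanol and silyl cleavage slow.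

Step 10
Reactants: 14 furan-3-carbaldehyde
Product: 15 3-(2-methoxyethenyl)furan (E/Z mixture)
Conditions: Ph3P(CH2OMe)Cl, KOt-Bu, THF, 0 °C to rt
Reagents that add atoms: (methoxymethyl)triphenylphosphonium chloride, COC[P+](c1ccccc1)(c1ccccc1)c1ccccc1.[Cl-]
Why: Wittig olefination with the methoxymethylidene ylide is the standard one-carbon homologation of an aromatic aldehyde, and the E/Z ratio is irrelevant.

Step 11
Reactants: 15 3-(2-methoxyethenyl)furan
Product: 16 2-(furan-3-yl)acetaldehyde
Conditions: 2 M aq. HCl, THF, rt to 40 °C; crude product used at once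
Reagents that add atoms: water, O
Why: Acid hydrolysis of the enol ether (C-protonation, hydration of the oxocarbenium ion, loss of methanol) should release the homologated aldehyde, and the unactivated 3-substituted furan should tolerate brief exposure to dilute acid.

Step 12
Reactants: 16 2-(furan-3-yl)acetaldehyde
Product: 17 1-(furan-3-yl)but-3-en-2-ol (racemic)
Conditions: CH2=CHMgBr, THF, −78 °C; aq. NH4Cl
Reagents that add atoms: vinylmagnesium bromide, C=C[Mg]Br
Why: Grignard 1,2-addition at low temperature should outrun enolisation of the arylacetaldehyde; the carbinol centre is formed without control, which is acceptable because it becomes C2 of furan B.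

Step 13
Reactants: 13 tert-butyl{[(2S,6E)-11,11-dimethoxy-2,7-dimethyl-10-methylideneundec-6-en-1-yl]oxy}diphenylsilane; 17 1-(furan-3-yl)but-3-en-2-ol
Product: 18 tert-butyl{[(2S,6E)-11-{[1-(furan-3-yl)but-3-en-2-yl]oxy}-11-methoxy-2,7-dimethyl-10-methylideneundec-6-en-1-yl]oxy}diphenylsilane (diastereomer mixture)
Conditions: 13 (1.3 equiv), 17 (1.0 equiv), pyridinium p-toluenesulfonate (5 mol%), toluene, 40 °C, reduced pressure to remove MeOH; unreacted 13 recovered
Reagents that add atoms: none
Why: Acid-catalysed transacetalisation through the conjugated oxocarbenium ion should exchange one methoxy group for the allylic alkoxy group, with removal of methanol driving the exchange and the limiting alcohol disfavouring double exchange.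

Step 14
Reactants: 18 mixed methyl acetal (diastereomer mixture)
Product: 20 tert-butyl{[(2S,6E)-9-[5-(furan-3-ylmethyl)furan-3-yl]-2,7-dimethylnon-6-en-1-yl]oxy}diphenylsilane, via methoxydihydrofuran 19 (not isolated)
Conditions: (H2IMes)(PCy3)Cl2Ru=CHPh (second-generation Grubbs catalyst, 5–10 mol%), CH2Cl2 (0.01 M), 40 °C; then CF3CO2H (0.1 equiv), rt, same flask
Reagents that add atoms: none
Why: The ruthenium benzylidene should exchange onto the monosubstituted vinyl group of the carbinol part, add across the 1,1-disubstituted alkene to a ruthenacyclobutane and, on cycloreversion, release ethylene and form the C3–C4 bond of furan B within the 2-methoxy-2,5-dihydrofuran 19. The closest known reaction type is the ring-closing metathesis of mixed allylic acetals of enals followed by acid-induced loss of alcohol to give furans. The one ring closed is five-membered (O1, C2, C3, C4, C5 of furan B) and is closed at the C3=C4 double bond, the two alkenes being held five atoms apart through the acetal oxygen. No lasting stereocentre is created, because trifluoroacetic acid ionises the methoxy group at the acetal carbon (C5) to an oxocarbenium ion and loss of the proton at the former carbinol carbon (C2) makes both mixed centres sp2. The step needs chemoselectivity for the two terminal alkenes over the trisubstituted chain alkene and the furan A double bonds: the former is hindered and could only close an eight- or nine-membered ring, and the latter are aromatic, so neither should compete. The 2,4-pattern is fixed by the connectivity of the acetal, so the aromatisation raises no regiochemical question.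

Step 15
Reactants: 20 bisfuran silyl ether
Product: 21 (2S,6E)-9-[5-(furan-3-ylmethyl)furan-3-yl]-2,7-dimethylnon-6-en-1-ol
Conditions: Bu4NF, THF, 0 °C to rt
Reagents that add atoms: none
Why: Fluoride-mediated desilylation is driven by the Si–F bond and should leave the furans and the alkene untouched.

Step 16
Reactants: 21 (2S,6E)-9-[5-(furan-3-ylmethyl)furan-3-yl]-2,7-dimethylnon-6-en-1-ol
Product: 22 (2S,6E)-9-[5-(furan-3-ylmethyl)furan-3-yl]-2,7-dimethylnon-6-enal
Conditions: Dess–Martin periodinane, NaHCO3, CH2Cl2, 0 °C to rt; used without chromatography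
Reagents that add atoms: none
Why: Buffered Dess–Martin oxidation is non-basic and mild, so the α-methyl stereocentre of the aldehyde should not epimerise and the furans should survive.

Step 17
Reactants: 23 3-methyltetronic acid (4-hydroxy-3-methylfuran-2(5H)-one)
Product: 24 4-methoxy-3-methylfuran-2(5H)-one
Conditions: Me2SO4, K2CO3, acetone, reflux
Reagents that add atoms: dimethyl sulfate, COS(=O)(=O)OC
Why: O-Alkylation of the vinylogous acid with a hard methylating agent should give the methyl tetronate, since C3 is already substituted and O-attack is favoured.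

Step 18
Reactants: 24 4-methoxy-3-methylfuran-2(5H)-one; 22 (2S,6E)-9-[5-(furan-3-ylmethyl)furan-3-yl]-2,7-dimethylnon-6-enal
Product: 26 5-{(2S,6E)-9-[5-(furan-3-ylmethyl)furan-3-yl]-1-hydroxy-2,7-dimethylnon-6-en-1-yl}-4-methoxy-3-methylfuran-2(5H)-one (diastereomer mixture), via lithiated tetronate 25 (not isolated)
Conditions: 24, LiN(i-Pr)2 (commercial solution), THF, −78 °C; then 22, −78 °C; aq. NH4Cl
Reagents that add atoms: none
Why: Deprotonation of the tetronate at C5 gives a lithium dienolate that should undergo aldol addition to the aldehyde faster than it enolises it at −78 °C; the new carbinol and C5 centres form as a mixture and are removed in the next step.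

Step 19
Reactants: 26 aldol adduct (diastereomer mixture)
Product: 28 (5Z)-5-{(2S,6E)-9-[5-(furan-3-ylmethyl)furan-3-yl]-2,7-dimethylnon-6-en-1-ylidene}-4-methoxy-3-methylfuran-2(5H)-one, via mesylate 27 (not isolated)
Conditions: MsCl, Et3N, CH2Cl2, 0 °C; then DBU, 0 °C to rt
Reagents that add atoms: none
Why: Mesylation followed by E1cB elimination through the C5 dienolate should give the exocyclic alkene, with the Z isomer favoured because it places the chain next to the ring oxygen and away from the 4-methoxy group.

Step 20
Reactants: 28 (5Z)-ylidene methyl tetronate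
Product: 29 (5Z)-5-{(2S,6E)-9-[5-(furan-3-ylmethyl)furan-3-yl]-2,7-dimethylnon-6-en-1-ylidene}-4-hydroxy-3-methylfuran-2(5H)-one
Conditions: n-PrSLi (from n-PrSH and n-BuLi), HMPA, rt; then dilute aq. HCl
Reagents that add atoms: none
Why: SN2 O-demethylation by the thiolate at the methyl carbon of the vinylogous ester releases the delocalised tetronate anion, which on acidification should give the tetronic acid without touching the alkenes or the stereocentre.

**Compound list**
1 | methyl (R)-3-hydroxy-2-methylpropanoate | OC[C@@H](C)C(=O)OC | starting material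
2 | methyl (R)-3-((tert-butyldiphenylsilyl)oxy)-2-methylpropanoate | CC(C)(C)[Si](c1ccccc1)(c1ccccc1)OC[C@@H](C)C(=O)OC | intermediate
3 | (S)-3-((tert-butyldiphenylsilyl)oxy)-2-methylpropan-1-ol | CC(C)(C)[Si](c1ccccc1)(c1ccccc1)OC[C@@H](C)CO | intermediate
4 | (R)-tert-butyl(3-iodo-2-methylpropoxy)diphenylsilane | CC(C)(C)[Si](c1ccccc1)(c1ccccc1)OC[C@@H](C)CI | intermediate
5 | (S)-tert-butyl((2-methylpent-4-en-1-yl)oxy)diphenylsilane | CC(C)(C)[Si](c1ccccc1)(c1ccccc1)OC[C@@H](C)CC=C | intermediate
6 | hex-5-yn-1-ol | C#CCCCCO | starting material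
7 | (E)-alkenylalane, dimethylaluminium alkoxide of 6-(dimethylalumanyl)-5-methylhex-5-en-1-ol | C[Al](C)/C=C(\C)CCCCO[Al](C)C | intermediate
8 | (E)-6-iodo-5-methylhex-5-en-1-ol | OCCCC/C(C)=C/I | intermediate
9 | (S)-9-[5-((tert-butyldiphenylsilyl)oxy)-4-methylpentyl]-9-borabicyclo[3.3.1]nonane | CC(C)(C)[Si](c1ccccc1)(c1ccccc1)OC[C@@H](C)CCCB1C2CCCC1CCC2 | intermediate
10 | (S,E)-11-((tert-butyldiphenylsilyl)oxy)-5,10-dimethylundec-5-en-1-ol | OCCCC/C(C)=C/CCC[C@H](C)CO[Si](c1ccccc1)(c1ccccc1)C(C)(C)C | intermediate
11 | (S,E)-11-((tert-butyldiphenylsilyl)oxy)-5,10-dimethylundec-5-enal | O=CCCC/C(C)=C/CCC[C@H](C)CO[Si](c1ccccc1)(c1ccccc1)C(C)(C)C | intermediate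
12 | (S,E)-11-((tert-butyldiphenylsilyl)oxy)-5,10-dimethyl-2-methylideneundec-5-enal | O=CC(=C)CC/C(C)=C/CCC[C@H](C)CO[Si](c1ccccc1)(c1ccccc1)C(C)(C)C | intermediate
13 | tert-butyl{[(2S,6E)-11,11-dimethoxy-2,7-dimethyl-10-methylideneundec-6-en-1-yl]oxy}diphenylsilane | COC(OC)C(=C)CC/C(C)=C/CCC[C@H](C)CO[Si](c1ccccc1)(c1ccccc1)C(C)(C)C | intermediate
14 | furan-3-carbaldehyde | O=Cc1ccoc1 | starting material
15 | 3-(2-methoxyethenyl)furan (E/Z mixture) | COC=Cc1ccoc1 | intermediate
16 | 2-(furan-3-yl)acetaldehyde | O=CCc1ccoc1 | intermediate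
17 | 1-(furan-3-yl)but-3-en-2-ol (racemic) | C=CC(O)Cc1ccoc1 | intermediate
18 | mixed methyl acetal of 12 with 17, (2S,6E), mixture at the acetal and carbinol carbons | C=CC(Cc1ccoc1)OC(OC)C(=C)CC/C(C)=C/CCC[C@H](C)CO[Si](c1ccccc1)(c1ccccc1)C(C)(C)C | intermediate
19 | 2-methoxy-5-(furan-3-ylmethyl)-3-[(3E,8S)-9-((tert-butyldiphenylsilyl)oxy)-3,8-dimethylnon-3-en-1-yl]-2,5-dihydrofuran (diastereomer mixture) | COC1OC(Cc2ccoc2)C=C1CC/C(C)=C/CCC[C@H](C)CO[Si](c1ccccc1)(c1ccccc1)C(C)(C)C | intermediate
20 | tert-butyl{[(2S,6E)-9-[5-(furan-3-ylmethyl)furan-3-yl]-2,7-dimethylnon-6-en-1-yl]oxy}diphenylsilane | CC(C)(C)[Si](c1ccccc1)(c1ccccc1)OC[C@@H](C)CCC/C=C(\C)CCc1coc(Cc2ccoc2)c1 | intermediate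
21 | (2S,6E)-9-[5-(furan-3-ylmethyl)furan-3-yl]-2,7-dimethylnon-6-en-1-ol | OC[C@@H](C)CCC/C=C(\C)CCc1coc(Cc2ccoc2)c1 | intermediate
22 | (2S,6E)-9-[5-(furan-3-ylmethyl)furan-3-yl]-2,7-dimethylnon-6-enal | O=C[C@@H](C)CCC/C=C(\C)CCc1coc(Cc2ccoc2)c1 | intermediate
23 | 3-methyltetronic acid (4-hydroxy-3-methylfuran-2(5H)-one) | CC1=C(O)COC1=O | starting material
24 | 4-methoxy-3-methylfuran-2(5H)-one | COC1=C(C)C(=O)OC1 | intermediate
25 | 5-lithio-4-methoxy-3-methylfuran-2(5H)-one (lithium dienolate) | COC1=C(C)C(=O)OC1[Li] | intermediate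
26 | aldol adduct, 5-(1-hydroxyalkyl) methyl tetronate, (2S,6E) in the chain, mixture at the carbinol carbon and C5 | COC1=C(C)C(=O)OC1C(O)[C@@H](C)CCC/C=C(\C)CCc1coc(Cc2ccoc2)c1 | intermediate
27 | methanesulfonate of 26 | COC1=C(C)C(=O)OC1C(OS(C)(=O)=O)[C@@H](C)CCC/C=C(\C)CCc1coc(Cc2ccoc2)c1 | intermediate
28 | (5Z)-5-{(2S,6E)-9-[5-(furan-3-ylmethyl)furan-3-yl]-2,7-dimethylnon-6-en-1-ylidene}-4-methoxy-3-methylfuran-2(5H)-one | CC1=C(OC)/C(=C/[C@@H](C)CCC/C=C(\C)CCc2coc(Cc3ccoc3)c2)OC1=O | intermediate
29 | (5Z)-5-{(2S,6E)-9-[5-(furan-3-ylmethyl)furan-3-yl]-2,7-dimethylnon-6-en-1-ylidene}-4-hydroxy-3-methylfuran-2(5H)-one (CNP0342578.1) | CC1=C(O)/C(=C/[C@@H](C)CCC/C=C(\C)CCc2coc(Cc3ccoc3)c2)OC1=O | target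

**Step count**
Total: 20 steps. Longest linear sequence: 15 steps (1, 2, 3, 4, 6, 7, 8, 9, 13, 14, 15, 16, 18, 19, 20, from compound 1).

**Steps most likely to fail**

1. Step 14 (metathesis and aromatisation). The acid-labile mixed acetal may ionise or exchange in the presence of the ruthenium species before the ring closes, or the acid-induced aromatisation may degrade the electron-rich bisfuran. The fallback carries C5 of furan B as an ester carbonyl and aromatises by reduction. It sets out from enal 12 and carbinol 17 and returns at 20. Enal 12 would be oxidised with NaClO2, NaH2PO4 and 2-methylbut-2-ene in t-BuOH/H2O to (S,E)-11-((tert-butyldiphenylsilyl)oxy)-5,10-dimethyl-2-methylideneundec-5-enoic acid F1. Steglich esterification with 17 (DCC, DMAP, CH2Cl2) would give the 1-(furan-3-yl)but-3-en-2-yl ester F2. Ring closure with (H2IMes)(PCy3)Cl2Ru=CHPh in toluene at 80 °C would give the α-substituted butenolide F3. Reduction with i-Bu2AlH in CH2Cl2 at −78 °C would give the lactol, which should lose water on mildly acidic work-up to furnish 20.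

2. Step 13 (mixed acetal). The equilibrium exchange may give a statistical mixture of unchanged, singly and doubly exchanged acetals, and conjugate addition to the oxocarbenium ion may compete. The fallback replaces the equilibrium by an irreversible substitution. It sets out from dimethyl acetal 13 and returns at 18. Treatment of 13 with acetyl chloride and catalytic ZnBr2 in CH2Cl2 at 0 °C would give the α-chloro methyl ether F4 and methyl acetate. Crude F4 would be added to alcohol 17 and i-Pr2NEt in CH2Cl2 at −40 °C to rt to give 18.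

3. Step 11 (enol ether hydrolysis). Acid-induced opening or oligomerisation of the furan and aldol self-condensation of the labile arylacetaldehyde may erode the yield. The fallback reaches the same aldehyde under neutral conditions. It sets out from furan-3-carbaldehyde 14 and returns at 16. Wittig methylenation (Ph3PCH3Br, KOt-Bu, Et2O) would give 3-ethenylfuran F5. Hydroboration with 9-BBN and oxidation with NaBO3 would give 2-(furan-3-yl)ethan-1-ol F6. Buffered Dess–Martin oxidation would give 16, used directly in step 12.

**Further compounds**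
F1 | step 14 | (S,E)-11-((tert-butyldiphenylsilyl)oxy)-5,10-dimethyl-2-methylideneundec-5-enoic acid | OC(=O)C(=C)CC/C(C)=C/CCC[C@H](C)CO[Si](c1ccccc1)(c1ccccc1)C(C)(C)C
F2 | step 14 | 1-(furan-3-yl)but-3-en-2-yl (S,E)-11-((tert-butyldiphenylsilyl)oxy)-5,10-dimethyl-2-methylideneundec-5-enoate | C=CC(Cc1ccoc1)OC(=O)C(=C)CC/C(C)=C/CCC[C@H](C)CO[Si](c1ccccc1)(c1ccccc1)C(C)(C)C
F3 | step 14 | 5-(furan-3-ylmethyl)-3-[(3E,8S)-9-((tert-butyldiphenylsilyl)oxy)-3,8-dimethylnon-3-en-1-yl]furan-2(5H)-one | O=C1OC(Cc2ccoc2)C=C1CC/C(C)=C/CCC[C@H](C)CO[Si](c1ccccc1)(c1ccccc1)C(C)(C)C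
F4 | step 13 | tert-butyl{[(2S,6E)-11-chloro-11-methoxy-2,7-dimethyl-10-methylideneundec-6-en-1-yl]oxy}diphenylsilane | COC(Cl)C(=C)CC/C(C)=C/CCC[C@H](C)CO[Si](c1ccccc1)(c1ccccc1)C(C)(C)C
F5 | step 11 | 3-ethenylfuran | C=Cc1ccoc1
F6 | step 11 | 2-(furan-3-yl)ethan-1-ol | OCCc1ccoc1
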